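**Retrosynthetic overview**

- Psiguadial A ⇐ double Vilsmeier formylation of the bis-deformyl benzoxepine.
- The oxepine ring is closed last, through the C1–O bond: protonation of a C10 exocyclic methylene, 1,2-shift of the 1α-hydrogen, and capture of the C1 cation by a tethered phenol.
- The seco-phenol ⇐ Friedel–Crafts C1′–aryl bond between phloroglucinol and a C4-(α-hydroxybenzyl) ketone, then C10 methylenation.
- Key C4–C1′ bond ⇐ [1,2]-Wittig rearrangement of a tertiary 4-O-benzyl ether, joining an α-oxy benzyl carbanion (an umpoled benzaldehyde carbon) to the former carbinol carbon C4 with retention.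
- The three carbocycles and the C4–C7 stereocentres come from (+)-aromadendrene by ozonolysis and C4–H hydroxylation; no carbocycle is built.

Assumption: commercial (+)-aromadendrene is the natural (1aR,4aR,7R,7aR,7bS) enantiomer. Aromadendrane numbering is used, C1′ is the benzylic carbon, and β is the face carrying the cyclopropane CMe2 carbon, H-5, and the target's C1–O and C4–C1′ bonds.

**Route**

Step 1
Reactants: 1 (+)-aromadendrene
Product: 3 4β-hydroxyapoaromadendrone, via apoaromadendrone 2 (not isolated)
Conditions: O3, substrate adsorbed on SiO2, −78 °C → rt; EtOAc elution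
Reagents that add atoms: ozone, [O-][O+]=O
Why: Ozonolysis followed by dry ozonation on silica gel, which inserts oxygen into tertiary C–H bonds with retention: the exocyclic alkene is cleaved to ketone 2, and C4–H, the most exposed and electron-rich tertiary C–H (C1–H is α to the ketone, C5–H is a hindered ring-fusion methine β to it, and the cyclopropyl C–H bonds are inert), is then hydroxylated with retention to give the 4β-OH/4α-Me centre.

Step 2
Reactants: 3 4β-hydroxyapoaromadendrone
Product: 4 4β-benzyloxyapoaromadendrone
Conditions: 2-benzyloxy-1-methylpyridinium triflate (2 equiv), MgO, PhCF3, 85 °C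
Reagents that add atoms: 2-benzyloxy-1-methylpyridinium triflate, C[n+]1ccccc1OCc1ccccc1.[O-]S(=O)(=O)C(F)(F)F
Why: Neutral benzyl transfer (Dudley benzylation): the pyridinium salt releases a benzyl cation equivalent that the hindered tertiary alcohol captures without base, so the ketone is not enolised and no stereocentre is touched.

Step 3
Reactants: 4 4β-benzyloxyapoaromadendrone
Product: 8 4β-[hydroxy(phenyl)methyl]-14-noraromadendran-10-one (both carbinol epimers), via lithium enolate 5 (not isolated), via α-lithiobenzyl ether 6 (not isolated), via dilithium alkoxide 7 (not isolated)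
Conditions: lithium diisopropylamide (1.1 equiv), THF, −78 °C; then sec-butyllithium (2.5 equiv), −78 → −20 °C; aq NH4Cl
Reagents that add atoms: none
Why: [1,2]-Wittig rearrangement: with the ketone masked as enolate 5, benzylic lithiation gives α-oxy carbanion 6 (an umpoled benzaldehyde carbon), which releases the tertiary C4 radical and recaptures it at carbon inside the solvent cage on the face the oxygen occupied (also the less hindered face, anti to the C5–C6 bond), so the C4–C1′ bond joins two formerly electrophilic carbons with retention at C4 (β); the new carbinol centre forms as a mixture and is erased in step 4.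

Step 4
Reactants: 8 4β-[hydroxy(phenyl)methyl]-14-noraromadendran-10-one; 9 phloroglucinol (5 equiv)
Product: 10 4β-[(S)-phenyl(2,4,6-trihydroxyphenyl)methyl]-14-noraromadendran-10-one
Conditions: TsOH·H2O (20 mol%), HFIP–CH2Cl2 (1:4), rt
Reagents that add atoms: none
Why: Friedel–Crafts benzylation: acid ionises the benzylic alcohol and the strongly nucleophilic phloroglucinol, used in excess, traps the cation irreversibly at carbon, whereas any capture by the cis-disposed C10 ketone oxygen is reversible and non-productive; C1′ is set under substrate control, the arene entering anti to the C5 branch on the rotamer that keeps phenyl over the tied-back C3 methylene (Felkin-type), which gives the (S) centre.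

Step 5
Reactants: 10 4β-[(S)-phenyl(2,4,6-trihydroxyphenyl)methyl]-14-noraromadendran-10-one
Product: 11 4β-[(S)-phenyl(2,4,6-trihydroxyphenyl)methyl]aromadendr-10(14)-ene
Conditions: Ph3PCH3Br (6 equiv), KOtBu (6 equiv), THF, 0 → 60 °C, under Ar
Reagents that add atoms: methyltriphenylphosphonium bromide, C[P+](c1ccccc1)(c1ccccc1)c1ccccc1.[Br-]
Why: Wittig methylenation: excess ylide first deprotonates the three phenols and then methylenates the ketone, and the 1α-H centre survives because the trans-fused ketone is the thermodynamically preferred epimer.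

Step 6
Reactants: 11 4β-[(S)-phenyl(2,4,6-trihydroxyphenyl)methyl]aromadendr-10(14)-ene
Product: 12 bis-deformyl psiguadial A
Conditions: (+)-camphor-10-sulfonic acid (20 mol%), HFIP–CH2Cl2 (1:4), 0 °C → rt, 0.01 M
Reagents that add atoms: none
Why: Proposed new method: Markovnikov protonation of the exocyclic alkene gives the tertiary C10 cation, the 1α-hydrogen migrates suprafacially to set 10α-H (C10 methyl β), and a flanking phenol held on the β-face by the C4 tether captures the resulting tertiary C1 cation in a seven-membered ring, setting C1 (direct capture at C10 would need an eight-membered ring); the closest known reaction type is Brønsted-acid-catalysed intramolecular alkene hydroalkoxylation with a 1,2-hydride shift, as in biomimetic cationic cycloetherifications.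

Step 7
Reactants: 12 bis-deformyl psiguadial A
Product: 14 psiguadial A, via bis(iminium) salt 13 (not isolated)
Conditions: POCl3 (3 equiv), DMF (6 equiv), EtOAc, 0 °C → rt; then H2O, 40 °C
Reagents that add atoms: N,N-dimethylformamide, CN(C)C=O; water, O
Why: Vilsmeier–Haack formylation: the only two free ring positions of the phloroglucinol mono-ether are each ortho/para to oxygen, so double formylation is regiochemically unambiguous, and hydrolysis of 13 gives the dialdehyde without touching a stereocentre.

**Compound list**

1 | (+)-aromadendrene (1α-H, 5β-H, 4α-Me) | C=C1CC[C@@H]2[C@H]([C@@H]3[C@H](C)CC[C@H]31)C2(C)C | starting material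
2 | apoaromadendrone (14-noraromadendran-10-one, trans-fused) | O=C1CC[C@@H]2[C@H]([C@@H]3[C@H](C)CC[C@H]31)C2(C)C | intermediate
3 | 4β-hydroxyapoaromadendrone | O=C1CC[C@@H]2[C@H]([C@@H]3[C@](O)(C)CC[C@H]31)C2(C)C | intermediate
4 | 4β-benzyloxyapoaromadendrone | O=C1CC[C@@H]2[C@H]([C@@H]3[C@](OCc4ccccc4)(C)CC[C@H]31)C2(C)C | intermediate
5 | lithium C9–C10 enolate of 4 | [Li]OC1=CC[C@@H]2[C@H]([C@@H]3[C@](OCc4ccccc4)(C)CC[C@H]31)C2(C)C | intermediate
6 | α-lithiobenzyl ether of enolate 5 | [Li]OC1=CC[C@@H]2[C@H]([C@@H]3[C@](OC([Li])c4ccccc4)(C)CC[C@H]31)C2(C)C | intermediate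
7 | dilithium enolate/alkoxide of 8 | [Li]OC1=CC[C@@H]2[C@H]([C@@H]3[C@](C(O[Li])c4ccccc4)(C)CC[C@H]31)C2(C)C | intermediate
8 | 4β-[hydroxy(phenyl)methyl]-14-noraromadendran-10-one (carbinol epimers) | O=C1CC[C@@H]2[C@H]([C@@H]3[C@](C(O)c4ccccc4)(C)CC[C@H]31)C2(C)C | intermediate
9 | phloroglucinol | Oc1cc(O)cc(O)c1 | starting material
10 | 4β-[(S)-phenyl(2,4,6-trihydroxyphenyl)methyl]-14-noraromadendran-10-one | O=C1CC[C@@H]2[C@H]([C@@H]3[C@]([C@@H](c4ccccc4)c4c(O)cc(O)cc4O)(C)CC[C@H]31)C2(C)C | intermediate
11 | 4β-[(S)-phenyl(2,4,6-trihydroxyphenyl)methyl]aromadendr-10(14)-ene | C=C1CC[C@@H]2[C@H]([C@@H]3[C@]([C@@H](c4ccccc4)c4c(O)cc(O)cc4O)(C)CC[C@H]31)C2(C)C | intermediate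
12 | bis-deformyl psiguadial A | C[C@H]1CC[C@@H]2[C@H]([C@@H]3[C@]4(C)CC[C@@]31Oc1cc(O)cc(O)c1[C@@H]4c1ccccc1)C2(C)C | intermediate
13 | bis(N,N-dimethyliminium) dichloride of 14 | C[C@H]1CC[C@@H]2[C@H]([C@@H]3[C@]4(C)CC[C@@]31Oc1c(C=[N+](C)C)c(O)c(C=[N+](C)C)c(O)c1[C@@H]4c1ccccc1)C2(C)C.[Cl-].[Cl-] | intermediate
14 | psiguadial A | C[C@H]1CC[C@@H]2[C@H]([C@@H]3[C@]4(C)CC[C@@]31Oc1c(C=O)c(O)c(C=O)c(O)c1[C@@H]4c1ccccc1)C2(C)C | target

**Step count and risks**

Total step count: 7. Longest linear sequence: 7 (1 → 14); phloroglucinol 9 enters at step 4.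

Most likely to fail, first: step 3. The lithiated ether can undergo α′,β-elimination, and cage escape of the C4 radical would erode retention. The fallback keeps the ketyl logic but makes it intermolecular. It sets out from 3: acylation with methyl chlorooxoacetate gives the methyl oxalate F1, and CsOH hydrolysis gives the cesium oxalate F2. Blue-light irradiation of F2 with [Ir(dF(CF3)ppy)2(dtbbpy)]PF6 and benzaldehyde releases the C4 radical by double decarboxylation. This radical cross-couples with the benzaldehyde ketyl on the β-face, anti to the C5–C6 bond, and the route is rejoined at 8.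

Second: step 4. The neopentyl-type benzylic cation may undergo a Wagner–Meerwein shift before capture, and the facial selectivity at C1′ rests on an acyclic model and may be low. The fallback avoids any cation at C1′ and sets that centre by protonation instead. It sets out from 8: Ph3PCH3Br/KOtBu gives the methylidene carbinol F3, and Dess–Martin periodinane gives the phenyl ketone F4. Addition of 2,4,6-tris(benzyloxy)phenyllithium F5 (from 1,3,5-tris(benzyloxy)benzene and n-BuLi) gives the tertiary carbinol F6. Li/NH3 then cleaves the doubly benzylic C–O bond and the three benzyl ethers in one operation, the diarylmethyl anion being protonated anti to C5 with the bulky aryl turned away from the C4 methyl. The route is rejoined at 11.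

Third: step 6. The C10 or C1 cation may lose a proton to ledene-type alkenes, which on re-protonation would scramble C10, or a second hydride shift may open the cyclopropane. The fallback reverses the order of the last two events so that no external acid is needed. It sets out from 11: Vilsmeier–Haack formylation (POCl3, DMF) gives the diformyl seco-phenol F7, a vinylogous carboxylic acid. Heating F7 in HFIP lets this internal acid protonate the alkene and close the ether through the same hydride shift, as in the last stage of the biogenesis. The route is rejoined at 14.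

**Further compounds**

F1 | step 3 | methyl oxalate of 3 | O=C1CC[C@@H]2[C@H]([C@@H]3[C@](OC(=O)C(=O)OC)(C)CC[C@H]31)C2(C)C
F2 | step 3 | cesium oxalate of 3 | O=C1CC[C@@H]2[C@H]([C@@H]3[C@](OC(=O)C(=O)[O-])(C)CC[C@H]31)C2(C)C.[Cs+]
F3 | step 4 | 4β-[hydroxy(phenyl)methyl]aromadendr-10(14)-ene | C=C1CC[C@@H]2[C@H]([C@@H]3[C@](C(O)c4ccccc4)(C)CC[C@H]31)C2(C)C
F4 | step 4 | 4β-benzoylaromadendr-10(14)-ene | C=C1CC[C@@H]2[C@H]([C@@H]3[C@](C(=O)c4ccccc4)(C)CC[C@H]31)C2(C)C
F5 | step 4 | 2,4,6-tris(benzyloxy)phenyllithium | [Li]c1c(OCc2ccccc2)cc(OCc2ccccc2)cc1OCc1ccccc1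
F6 | step 4 | 4β-[hydroxy(phenyl)(2,4,6-tris(benzyloxy)phenyl)methyl]aromadendr-10(14)-ene | C=C1CC[C@@H]2[C@H]([C@@H]3[C@](C(O)(c4ccccc4)c4c(OCc5ccccc5)cc(OCc5ccccc5)cc4OCc4ccccc4)(C)CC[C@H]31)C2(C)C
F7 | step 6 | 4β-[(S)-(3,5-diformyl-2,4,6-trihydroxyphenyl)(phenyl)methyl]aromadendr-10(14)-ene | C=C1CC[C@@H]2[C@H]([C@@H]3[C@]([C@@H](c4ccccc4)c4c(O)c(C=O)c(O)c(C=O)c4O)(C)CC[C@H]31)C2(C)C
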